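The route rests on disconnecting C16–C17, the bond between the carbinol carbon and C2 of the oxane ring. The key step exploits ring oxygen O1, which makes C2 a configurationally stable equatorial carbanion and later binds magnesium. In one operation an equatorial 2-stannyl oxane, already carrying C4–O, C5–Me and the C6 propenyl group, is relayed through lithium to magnesium with retention. It is then added to the C16 aldehyde of the complete tetraene–dihydropyranone chain. This forms the bond, fixes the 2,6-cis ring and should set C16 syn to O1. The precursors are a tin-bearing oxane and a C1–C16 dienal; only desilylation follows.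

Key step: step 21

Remark on the chemistry: chain atoms are numbered C1 (lactone carbonyl) to C24 (propenyl methyl). The oxane atoms are O1, C2 (= C17), C3, C4 (= C19), C5 (= C20) and C6 (= C21). The structure as drawn corresponds to 5S,10R,16S,17S,19R,20S,21S, with O1 and the C16 hydroxyl syn.

**Eastern fragment (oxane), steps 1–7**

Step 1
Reactants: 1 (R)-4-benzyl-3-propanoyl-1,3-oxazolidin-2-one; 2 (E)-but-2-enal
Product: 3 (R)-4-benzyl-3-[(2R,3S,4E)-3-hydroxy-2-methylhex-4-enoyl]-1,3-oxazolidin-2-one
Conditions: Bu2BOTf, Et3N, CH2Cl2, 0 °C; 2, −78 to 0 °C; H2O2, MeOH, pH 7 phosphate buffer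
Reagents that add atoms: none
Why: Evans boron aldol, in which the Z-boron enolate reacts through a Zimmerman–Traxler chair on the face away from the benzyl group and so sets C20 and C21 as the syn pair.

Step 2
Reactants: 3 (R)-4-benzyl-3-[(2R,3S,4E)-3-hydroxy-2-methylhex-4-enoyl]-1,3-oxazolidin-2-one
Product: 4 (2R,3S,4E)-3-hydroxy-N-methoxy-N,2-dimethylhex-4-enamide
Conditions: MeNH(OMe)·HCl, Me3Al, CH2Cl2, −20 °C to rt
Reagents that add atoms: N,O-dimethylhydroxylamine hydrochloride, CNOC.Cl
Why: Aluminium-amide transamination to the Weinreb amide is assisted by the free β-hydroxyl, attacks only the exocyclic acyl group and leaves both stereocentres untouched.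

Step 3
Reactants: 4 (2R,3S,4E)-3-hydroxy-N-methoxy-N,2-dimethylhex-4-enamide; 5 ethyl acetate
Product: 6 ethyl (4R,5S,6E)-5-hydroxy-4-methyl-3-oxooct-6-enoate
Conditions: 5, LiN(iPr)2 (excess), THF, −78 °C; then 4, −78 to −30 °C; AcOH quench
Reagents that add atoms: none
Why: Claisen-type acylation of the ester enolate by the Weinreb amide stops at the β-keto ester, because the chelated tetrahedral adduct and then the product enolate are inert to further attack.

Step 4
Reactants: 6 ethyl (4R,5S,6E)-5-hydroxy-4-methyl-3-oxooct-6-enoate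
Product: 8 (4R,5S,6S)-4-hydroxy-5-methyl-6-[(E)-prop-1-enyl]oxan-2-one, via syn-diol ester 7 (not isolated)
Conditions: Et2BOMe, NaBH4, THF/MeOH, −78 °C; aqueous work-up, MeOH azeotrope; then PPTS (cat.), toluene, 60 °C
Reagents that add atoms: none
Why: Narasaka–Prasad reduction, in which boron ties the C21 hydroxyl and the C19 ketone into a six-membered chelate and external hydride sets C19 1,3-syn to C21, followed by acid-catalysed lactonisation of the δ-hydroxy ester.

Step 5
Reactants: 8 (4R,5S,6S)-4-hydroxy-5-methyl-6-[(E)-prop-1-enyl]oxan-2-one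
Product: 9 (4R,5R,6S)-5-methyl-6-[(E)-prop-1-enyl]-4-(triethylsilyloxy)oxan-2-one
Conditions: Et3SiCl, imidazole, CH2Cl2, 0 °C to rt
Reagents that add atoms: chlorotriethylsilane, CC[Si](Cl)(CC)CC
Why: Standard silylation under a mild base that should not trigger β-elimination of the β-oxygenated lactone (the C20 descriptor changes only because silicon alters the priorities).

Step 6
Reactants: 9 (4R,5R,6S)-5-methyl-6-[(E)-prop-1-enyl]-4-(triethylsilyloxy)oxan-2-one
Product: 10 (4R,5R,6S)-5-methyl-6-[(E)-prop-1-enyl]-4-(triethylsilyloxy)oxan-2-ol (anomeric mixture)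
Conditions: iBu2AlH, CH2Cl2, −78 °C; aqueous potassium sodium tartrate
Reagents that add atoms: none
Why: Partial reduction of a δ-lactone stops at the lactol because the tetrahedral aluminate is stable at −78 °C.

Step 7
Reactants: 10 (4R,5R,6S)-5-methyl-6-[(E)-prop-1-enyl]-4-(triethylsilyloxy)oxan-2-ol
Product: 12 tributyl[(2R,4R,5R,6S)-5-methyl-6-[(E)-prop-1-enyl]-4-(triethylsilyloxy)oxan-2-yl]stannane (tin equatorial; 2,6-cis), via axial anomeric chloride 11 (not isolated)
Conditions: Me2C=C(Cl)NMe2, CH2Cl2, 0 °C; solvent exchange; Bu3SnLi (from Bu3SnH and LiN(iPr)2), THF, −78 °C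
Reagents that add atoms: tributylstannane, CCCC[SnH](CCCC)CCCC
Why: Neutral chlorination with the α-chloroenamine gives the anomerically stabilised axial chloride, and SN2 displacement by Bu3SnLi with inversion places tin equatorial, which sets C17.

**Western fragment (C8–C16), steps 8–14**

Step 8
Reactants: 13 (S)-4-benzyl-3-propanoyl-1,3-oxazolidin-2-one; 14 3-bromoprop-1-yne
Product: 15 (S)-4-benzyl-3-[(2R)-2-methylpent-4-ynoyl]-1,3-oxazolidin-2-one
Conditions: NaN(SiMe3)2, THF, −78 °C; 14, −78 to −40 °C
Reagents that add atoms: none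
Why: Evans alkylation, in which the chelated Z-sodium enolate is alkylated on the face away from the benzyl group and so sets C10 as R.

Step 9
Reactants: 15 (S)-4-benzyl-3-[(2R)-2-methylpent-4-ynoyl]-1,3-oxazolidin-2-one
Product: 16 (2R)-2-methylpent-4-yn-1-ol
Conditions: LiBH4, MeOH (1 equiv), Et2O, 0 °C
Reagents that add atoms: none
Why: Reductive removal of the auxiliary proceeds at the exocyclic acyl group without enolisation, so C10 is kept.

Step 10
Reactants: 16 (2R)-2-methylpent-4-yn-1-ol
Product: 18 (2R,4E)-5-iodo-2,4-dimethylpent-4-en-1-ol, via alkenylalane 17 (not isolated)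
Conditions: Me3Al, Cp2ZrCl2 (cat.), CH2Cl2, 0 °C to rt; then I2, THF, −30 °C
Reagents that add atoms: trimethylaluminium, C[Al](C)C; iodine, II
Why: Zirconium-catalysed Negishi carboalumination adds methyl and aluminium syn across the terminal alkyne with aluminium at the terminus, and iodinolysis with retention gives the E-iodoalkene (C12=C13).

Step 11
Reactants: 18 (2R,4E)-5-iodo-2,4-dimethylpent-4-en-1-ol; 19 N-methoxy-N-methylprop-2-enamide
Product: 20 (2E,4E,7R)-8-hydroxy-N-methoxy-N,5,7-trimethylocta-2,4-dienamide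
Conditions: Pd(OAc)2 (cat.), Bu4NCl, K2CO3, DMF, rt
Reagents that add atoms: none
Why: Heck reaction under Jeffery conditions, in which syn-insertion and syn-β-hydride elimination give the new E-alkene (C14=C15) while the geometry of the iodoalkene is retained.

Step 12
Reactants: 20 (2E,4E,7R)-8-hydroxy-N-methoxy-N,5,7-trimethylocta-2,4-dienamide
Product: 21 (2E,4E,7R)-N-methoxy-N,5,7-trimethyl-8-oxoocta-2,4-dienamide
Conditions: Dess–Martin periodinane, CH2Cl2, 0 °C to rt
Reagents that add atoms: none
Why: Dess–Martin oxidation is non-basic, so the α-stereocentre C10 of the new aldehyde should not epimerise.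

Step 13
Reactants: 21 (2E,4E,7R)-N-methoxy-N,5,7-trimethyl-8-oxoocta-2,4-dienamide; 22 ethyl(triphenyl)phosphonium iodide
Product: 23 (2E,4E,7R,8Z)-9-iodo-N-methoxy-N,5,7-trimethyldeca-2,4,8-trienamide
Conditions: 22, n-BuLi, THF, 0 °C; I2, −78 °C; NaN(SiMe3)2, −20 °C; then 21, −78 °C
Reagents that add atoms: iodine, II
Why: Stork–Zhao-type Wittig olefination, in which the non-stabilised α-iodo ylide reacts under kinetic control through the cis-oxaphosphetane and places iodine cis to the chain (Z, C8=C9).

Step 14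
Reactants: 23 (2E,4E,7R,8Z)-9-iodo-N-methoxy-N,5,7-trimethyldeca-2,4,8-trienamide
Product: 24 (2E,4E,7R,8Z)-9-iodo-5,7-dimethyldeca-2,4,8-trienal
Conditions: iBu2AlH, THF, −78 °C; aqueous potassium sodium tartrate
Reagents that add atoms: none
Why: Weinreb amide reduction stops at the aldehyde because the chelated aluminate collapses only on work-up, and the iodoalkene is inert.

**Lactone piece (C1–C7), steps 15–19, and completion of the western half, step 20**

Step 15
Reactants: 25 prop-2-yn-1-ol
Product: 26 (E)-3-(tributylstannyl)prop-2-en-1-ol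
Conditions: Bu3SnH, AIBN (cat.), neat, 80 °C
Reagents that add atoms: tributylstannane, CCCC[SnH](CCCC)CCCC
Why: Radical hydrostannation under equilibrating conditions favours the terminal E-vinylstannane, which is separated from its isomers by chromatography.

Step 16
Reactants: 26 (E)-3-(tributylstannyl)prop-2-en-1-ol
Product: 27 (E)-3-(tributylstannyl)prop-2-enal
Conditions: MnO2, CH2Cl2, rt
Reagents that add atoms: none
Why: MnO2 oxidises the allylic alcohol selectively and neutrally, so the carbon–tin bond and the E-geometry are kept.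

Step 17
Reactants: 27 (E)-3-(tributylstannyl)prop-2-enal; 28 allyl(tributyl)stannane
Product: 29 (1E,3S)-1-(tributylstannyl)hexa-1,5-dien-3-ol
Conditions: (S)-BINOL (cat.), Ti(OiPr)4 (cat.), 4 Å molecular sieves, CH2Cl2, −20 °C
Reagents that add atoms: none
Why: Keck asymmetric allylation, in which the (S)-BINOL–titanium Lewis acid directs the allyl group to the Si face of the enal and sets C5 as S.

Step 18
Reactants: 29 (1E,3S)-1-(tributylstannyl)hexa-1,5-dien-3-ol; 30 prop-2-enoyl chloride
Product: 31 (1E,3S)-1-(tributylstannyl)hexa-1,5-dien-3-yl prop-2-enoate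
Conditions: Et3N, DMAP (cat.), CH2Cl2, 0 °C
Reagents that add atoms: none
Why: Simple O-acylation, which does not touch the C5–O bond and therefore keeps the configuration.

Step 19
Reactants: 31 (1E,3S)-1-(tributylstannyl)hexa-1,5-dien-3-yl prop-2-enoate
Product: 32 (6S)-6-[(E)-2-(tributylstannyl)ethenyl]-5,6-dihydro-2H-pyran-2-one
Conditions: second-generation Grubbs catalyst (cat.), CH2Cl2, 40 °C
Reagents that add atoms: none
Why: Ring-closing metathesis joins the acrylate and the terminal allyl alkene to the six-membered lactone, while the hindered stannyl-substituted alkene should stay out of the catalytic cycle.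

Step 20
Reactants: 24 (2E,4E,7R,8Z)-9-iodo-5,7-dimethyldeca-2,4,8-trienal; 32 (6S)-6-[(E)-2-(tributylstannyl)ethenyl]-5,6-dihydro-2H-pyran-2-one
Product: 33 (2E,4E,7R,8Z,10E)-5,7,9-trimethyl-11-[(2S)-6-oxo-3,6-dihydro-2H-pyran-2-yl]undeca-2,4,8,10-tetraenal
Conditions: copper thiophene-2-carboxylate Cu(O2CC4H3S), NMP, 0 °C to rt
Reagents that add atoms: none
Why: Copper-mediated Stille-type coupling joins the two alkenyl partners with retention of both geometries, tolerates the aldehyde and avoids zerovalent palladium, which could ionise the allylic C5–O bond of the lactone.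

**Union and completion, steps 21–22**

Step 21
Reactants: 12 tributyl[(2R,4R,5R,6S)-5-methyl-6-[(E)-prop-1-enyl]-4-(triethylsilyloxy)oxan-2-yl]stannane; 33 (2E,4E,7R,8Z,10E)-5,7,9-trimethyl-11-[(2S)-6-oxo-3,6-dihydro-2H-pyran-2-yl]undeca-2,4,8,10-tetraenal
Product: 36 19-O-triethylsilyl ether of the target (16S,17S), via equatorial organolithium 34 (not isolated), via equatorial Grignard reagent 35 (not isolated)
Conditions: 12, n-BuLi, THF, −78 °C; MgBr2·OEt2, −78 °C; transfer by cannula into 33, THF, −78 °C; pH 7 phosphate buffer at −78 °C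
Reagents that add atoms: none
Why: Tin–lithium exchange on the equatorial C2–Sn bond of 12 gives the α-alkoxy organolithium 34, MgBr2·OEt2 turns it into the less basic Grignard reagent 35, and 35 adds in the 1,2-mode to the C16 aldehyde of 33 through a closed four-centre transition state. The closest known reaction type is the addition of 2-deoxypyranosyl lithium and magnesium reagents, made from anomeric stannanes, to aldehydes. No ring is closed, since the oxane enters intact. C17 (oxane C2) keeps its equatorial, 2,6-cis configuration because the carbanion next to O1 is configurationally stable at −78 °C and both metal exchanges and the C–C bond formation run with retention. C16 is controlled by magnesium bridging O1 and the aldehyde oxygen: in the incipient five-membered chelate the dienyl chain lies trans to C3, so the Re face of the aldehyde is attacked and the syn (16S,17S) carbinol should result. The step needs aldehyde-over-lactone chemoselectivity and no Wittig-type rearrangement towards the allylic C6–O1 bond; the first is secured by the low basicity of 35, inverse addition and a cold buffered quench, the second by the equatorial carbanion and the equatorial propenyl group pointing away from each other.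

Step 22
Reactants: 36 19-O-triethylsilyl ether of the target
Product: 37 (6S)-6-[(1E,3Z,5R,7E,9E,11S)-11-hydroxy-11-[(2S,4R,5S,6S)-4-hydroxy-5-methyl-6-[(E)-prop-1-enyl]oxan-2-yl]-3,5,7-trimethylundeca-1,3,7,9-tetraenyl]-5,6-dihydro-2H-pyran-2-one (target)
Conditions: HF·pyridine, pyridine, THF, 0 °C
Reagents that add atoms: none
Why: Fluoride cleavage of the triethylsilyl ether under pyridine-buffered conditions should spare the base-sensitive lactone and the acid-sensitive dienyl carbinol and touches no stereocentre.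

**Compound list**

1 | (R)-4-benzyl-3-propanoyl-1,3-oxazolidin-2-one | CCC(=O)N1[C@H](Cc2ccccc2)COC1=O | starting material
2 | (E)-but-2-enal | C/C=C/C=O | starting material
3 | (R)-4-benzyl-3-[(2R,3S,4E)-3-hydroxy-2-methylhex-4-enoyl]-1,3-oxazolidin-2-one | C/C=C/[C@H](O)[C@@H](C)C(=O)N1[C@H](Cc2ccccc2)COC1=O | intermediate
4 | (2R,3S,4E)-3-hydroxy-N-methoxy-N,2-dimethylhex-4-enamide | C/C=C/[C@H](O)[C@@H](C)C(=O)N(C)OC | intermediate
5 | ethyl acetate | CCOC(C)=O | starting material
6 | ethyl (4R,5S,6E)-5-hydroxy-4-methyl-3-oxooct-6-enoate | C/C=C/[C@H](O)[C@@H](C)C(=O)CC(=O)OCC | intermediate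
7 | ethyl (3R,4S,5S,6E)-3,5-dihydroxy-4-methyloct-6-enoate (not isolated) | C/C=C/[C@H](O)[C@@H](C)[C@H](O)CC(=O)OCC | intermediate
8 | (4R,5S,6S)-4-hydroxy-5-methyl-6-[(E)-prop-1-enyl]oxan-2-one | C/C=C/[C@@H]1OC(=O)C[C@@H](O)[C@@H]1C | intermediate
9 | (4R,5R,6S)-5-methyl-6-[(E)-prop-1-enyl]-4-(triethylsilyloxy)oxan-2-one | C/C=C/[C@@H]1OC(=O)C[C@@H](O[Si](CC)(CC)CC)[C@@H]1C | intermediate
10 | (4R,5R,6S)-5-methyl-6-[(E)-prop-1-enyl]-4-(triethylsilyloxy)oxan-2-ol, anomeric mixture | C/C=C/[C@@H]1OC(O)C[C@@H](O[Si](CC)(CC)CC)[C@@H]1C | intermediate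
11 | {[(2S,4R,5R,6S)-2-chloro-5-methyl-6-[(E)-prop-1-enyl]oxan-4-yl]oxy}triethylsilane, chlorine axial (not isolated) | C/C=C/[C@@H]1O[C@@H](Cl)C[C@@H](O[Si](CC)(CC)CC)[C@@H]1C | intermediate
12 | tributyl[(2R,4R,5R,6S)-5-methyl-6-[(E)-prop-1-enyl]-4-(triethylsilyloxy)oxan-2-yl]stannane, tin equatorial | C/C=C/[C@@H]1O[C@H]([Sn](CCCC)(CCCC)CCCC)C[C@@H](O[Si](CC)(CC)CC)[C@@H]1C | intermediate
13 | (S)-4-benzyl-3-propanoyl-1,3-oxazolidin-2-one | CCC(=O)N1[C@@H](Cc2ccccc2)COC1=O | starting material
14 | 3-bromoprop-1-yne | C#CCBr | starting material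
15 | (S)-4-benzyl-3-[(2R)-2-methylpent-4-ynoyl]-1,3-oxazolidin-2-one | C#CC[C@@H](C)C(=O)N1[C@@H](Cc2ccccc2)COC1=O | intermediate
16 | (2R)-2-methylpent-4-yn-1-ol | C#CC[C@@H](C)CO | intermediate
17 | (E)-alkenyl(dimethyl)alane of 16, oxygen bound to dimethylaluminium (not isolated) | C[Al](C)/C=C(\C)C[C@@H](C)CO[Al](C)C | intermediate
18 | (2R,4E)-5-iodo-2,4-dimethylpent-4-en-1-ol | I/C=C(\C)C[C@@H](C)CO | intermediate
19 | N-methoxy-N-methylprop-2-enamide | C=CC(=O)N(C)OC | starting material
20 | (2E,4E,7R)-8-hydroxy-N-methoxy-N,5,7-trimethylocta-2,4-dienamide | CON(C)C(=O)/C=C/C=C(\C)C[C@@H](C)CO | intermediate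
21 | (2E,4E,7R)-N-methoxy-N,5,7-trimethyl-8-oxoocta-2,4-dienamide | CON(C)C(=O)/C=C/C=C(\C)C[C@@H](C)C=O | intermediate
22 | ethyl(triphenyl)phosphonium iodide | CC[P+](c1ccccc1)(c1ccccc1)c1ccccc1.[I-] | starting material
23 | (2E,4E,7R,8Z)-9-iodo-N-methoxy-N,5,7-trimethyldeca-2,4,8-trienamide | CON(C)C(=O)/C=C/C=C(\C)C[C@@H](C)/C=C(C)\I | intermediate
24 | (2E,4E,7R,8Z)-9-iodo-5,7-dimethyldeca-2,4,8-trienal | O=C/C=C/C=C(\C)C[C@@H](C)/C=C(C)\I | intermediate
25 | prop-2-yn-1-ol | C#CCO | starting material
26 | (E)-3-(tributylstannyl)prop-2-en-1-ol | CCCC[Sn](CCCC)(CCCC)/C=C/CO | intermediate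
27 | (E)-3-(tributylstannyl)prop-2-enal | CCCC[Sn](CCCC)(CCCC)/C=C/C=O | intermediate
28 | allyl(tributyl)stannane | C=CC[Sn](CCCC)(CCCC)CCCC | starting material
29 | (1E,3S)-1-(tributylstannyl)hexa-1,5-dien-3-ol | CCCC[Sn](CCCC)(CCCC)/C=C/[C@@H](O)CC=C | intermediate
30 | prop-2-enoyl chloride | C=CC(=O)Cl | starting material
31 | (1E,3S)-1-(tributylstannyl)hexa-1,5-dien-3-yl prop-2-enoate | CCCC[Sn](CCCC)(CCCC)/C=C/[C@@H](OC(=O)C=C)CC=C | intermediate
32 | (6S)-6-[(E)-2-(tributylstannyl)ethenyl]-5,6-dihydro-2H-pyran-2-one | CCCC[Sn](CCCC)(CCCC)/C=C/[C@@H]1CC=CC(=O)O1 | intermediate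
33 | (2E,4E,7R,8Z,10E)-5,7,9-trimethyl-11-[(2S)-6-oxo-3,6-dihydro-2H-pyran-2-yl]undeca-2,4,8,10-tetraenal | O=C/C=C/C=C(\C)C[C@@H](C)/C=C(C)\C=C\[C@@H]1CC=CC(=O)O1 | intermediate
34 | equatorial 2-lithio oxane from 12 (not isolated) | C/C=C/[C@@H]1O[C@H]([Li])C[C@@H](O[Si](CC)(CC)CC)[C@@H]1C | intermediate
35 | equatorial oxan-2-ylmagnesium bromide from 34 (not isolated) | C/C=C/[C@@H]1O[C@H]([Mg]Br)C[C@@H](O[Si](CC)(CC)CC)[C@@H]1C | intermediate
36 | 19-O-triethylsilyl ether of the target (16S,17S) | C/C=C/[C@@H]1O[C@H]([C@@H](O)/C=C/C=C(\C)C[C@@H](C)/C=C(C)\C=C\[C@@H]2CC=CC(=O)O2)C[C@@H](O[Si](CC)(CC)CC)[C@@H]1C | intermediate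
37 | (6S)-6-[(1E,3Z,5R,7E,9E,11S)-11-hydroxy-11-[(2S,4R,5S,6S)-4-hydroxy-5-methyl-6-[(E)-prop-1-enyl]oxan-2-yl]-3,5,7-trimethylundeca-1,3,7,9-tetraenyl]-5,6-dihydro-2H-pyran-2-one | C/C=C/[C@@H]1O[C@H]([C@@H](O)/C=C/C=C(\C)C[C@@H](C)/C=C(C)\C=C\[C@@H]2CC=CC(=O)O2)C[C@@H](O)[C@@H]1C | target

Total step count: 22.
Longest linear sequence: 10 steps (8, 9, 10, 11, 12, 13, 14, 20, 21, 22).

**Steps most likely to fail**

Step 21. Chelation of magnesium by O1 may be too weak, which would erode facial selectivity at the C16 carbonyl. Some of the carbanion may also be lost to proton transfer from the lactone.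
- The fallback moves control of C16 from the addition to a reagent-controlled reduction.
- It sets out from 36, whatever its composition at C16. Oxidation with MnO2 (CH2Cl2, rt, only the dienylic alcohol reacts) would give the C16 dienone F1.
- A Corey–Bakshi–Shibata reduction ((S)-2-methyl-CBS-oxazaborolidine, catecholborane, toluene, −78 °C) should then deliver hydride to the Re face. The Felkin–Anh model with O1 as the polar substituent favours the same face.
- The route is rejoined at 36.

Step 7. Loss of HCl from the anomeric chloride to the cyclic enol ether, or electron transfer from the stannyl anion with scrambling of the anomeric configuration, may compete with clean inversion.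
- The fallback avoids tin and sets out from lactol 10. PhSSPh and Bu3P (CH2Cl2, rt) would give the 2-(phenylsulfanyl)oxane F2.
- Reductive lithiation with lithium 4,4'-di-tert-butylbiphenylide (THF, −78 °C) gives first the axial 2-lithio oxane F3.
- Brief warming to −20 °C should equilibrate F3 to the more stable equatorial organolithium.
- The route is rejoined at 34.

Step 13. The α-iodo ylide is formed in several operations and is basic. Incomplete conversion, erosion of Z-selectivity and epimerisation of the α-stereocentre of the aldehyde are the likely problems.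
- The fallback builds the trisubstituted haloalkene by cross-coupling and sets out from aldehyde 21. A Corey–Fuchs reaction (CBr4, PPh3, CH2Cl2, 0 °C) would give the 1,1-dibromoalkene F4.
- A trans-selective Negishi methylation (MeZnCl, PdCl2(DPEphos) cat., THF, 0 °C) replaces only the less hindered bromine and gives the (Z)-bromoalkene F5.
- A copper-catalysed halogen exchange with retention (CuI cat., NaI, N,N'-dimethylethane-1,2-diamine, dioxane, heat) then gives the iodide.
- The route is rejoined at 23.

**Further compounds**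

F1 | step 21 | C16 dienone (16-oxo analogue of 36) | C/C=C/[C@@H]1O[C@H](C(=O)/C=C/C=C(\C)C[C@@H](C)/C=C(C)\C=C\[C@@H]2CC=CC(=O)O2)C[C@@H](O[Si](CC)(CC)CC)[C@@H]1C
F2 | step 7 | 2-(phenylsulfanyl)oxane from 10, anomeric mixture | C/C=C/[C@@H]1OC(Sc2ccccc2)C[C@@H](O[Si](CC)(CC)CC)[C@@H]1C
F3 | step 7 | axial 2-lithio oxane | C/C=C/[C@@H]1O[C@@H]([Li])C[C@@H](O[Si](CC)(CC)CC)[C@@H]1C
F4 | step 13 | (2E,4E,7R)-9,9-dibromo-N-methoxy-N,5,7-trimethylnona-2,4,8-trienamide | CON(C)C(=O)/C=C/C=C(\C)C[C@@H](C)C=C(Br)Br
F5 | step 13 | (2E,4E,7R,8Z)-9-bromo-N-methoxy-N,5,7-trimethyldeca-2,4,8-trienamide | CON(C)C(=O)/C=C/C=C(\C)C[C@@H](C)/C=C(C)\Br
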